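## Retrosynthetic overview

1. Target 19 ⇐ desilylation/acetylation ⇐ C2–C3 vinylogous Mukaiyama aldol of silyl trienol ether 3 (ring B) with aldehyde 16.
2. 16 ⇐ thioester reduction and O5 propanoylation ⇐ C4–C5 anti propanoate aldol on enal 10.
3. 10 ⇐ C7–C8 vinylogous aldol of trienol ether 7 (ring A) with 3-ethoxymethacrolein, then acid-induced loss of ethanol to the (E)-enal.
4. 7 ⇐ 5 ⇐ key step: the aromatic, C2v-symmetric pyranone 1 is converted to the non-aromatic trienol ether 3 and desymmetrised by a catalytic enantioselective anti vinylogous aldol with propanal (sets C2′, C3′).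
5. No ring is constructed: rings A and B both come intact from 1. Ring A is elaborated first on both ethyl arms; ring B is attached last on one arm.

Labels: chain carbons C1–C9 follow the non-6-ene name of the target (C2 carries ring B, C8 carries ring A); C2′/C3′ are the stereocentres of the hydroxypentyl arm on ring A. Target configuration: 2R,3R,4R,5R,6E,8S,2′S,3′S.

Catalyst: "bisphosphoramide" means two N,N′-dimethyl-1,1′-binaphthyl-2,2′-diamine phosphoramide units joined by an N,N′-dimethylpentane-1,5-diamine linker, used with SiCl4.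

Assumption 1: 2,6-diethyl-3,5-dimethyl-4H-pyran-4-one (1) is bought as a catalogue γ-pyrone.

Assumption 2: the (R,R)-bisphosphoramide is taken as the enantiomer that exposes the aldehyde Re face; if the sense is the reverse with these nucleophiles, (R,R) and (S,S) are exchanged in steps 2, 4, 6 and 9.

## Route

Step 1
Reactants: 1 2,6-diethyl-3,5-dimethyl-4H-pyran-4-one
Product: 3 tert-butyl{[(2Z)-6-ethyl-2-ethylidene-3,5-dimethyl-2H-pyran-4-yl]oxy}dimethylsilane, via silyloxypyrylium triflate 2 (not isolated)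
Conditions: TBSOTf (1.1 equiv), Et3N (1.5 equiv), Et2O, 0 °C; pentane, filter, distil
Reagents that add atoms: TBSOTf, CC(C)(C)[Si](C)(C)OS(=O)(=O)C(F)(F)F
Why: Soft enolisation: TBSOTf silylates the pyranone oxygen to pyrylium 2, whose activated 2-ethyl CH2 is deprotonated by Et3N, trading ring aromaticity for a nucleophilic 2-alkylidene-2H-pyran (Z because the ethylidene methyl avoids the C3 methyl); only one arm reacts because neutral 3 has no carbonyl left to silylate.

Step 2
Reactants: 3 silyl trienol ether; 4 propanal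
Product: 5 2-ethyl-6-[(2S,3S)-3-hydroxypentan-2-yl]-3,5-dimethyl-4H-pyran-4-one
Conditions: SiCl4 (1.2 equiv), (R,R)-bisphosphoramide (5 mol %), i-Pr2NEt (10 mol %), CH2Cl2, −78 °C; aq NaHCO3
Reagents that add atoms: none
Why: Proposed new method: 3 is a ring-oxygen-substituted silyl dienol ether of the same type as the dioxinone-derived dienol ethers used in Lewis-base-activated SiCl4 vinylogous Mukaiyama aldol reactions (closest known reaction), so propanal bound to the chiral bisphosphoramide–SiCl3 cation should be attacked on its Re face by the exocyclic γ-carbon through an open, anti-selective transition state, with re-aromatisation to the pyranone and loss of the TBS group as driving force; this one C–C bond formation breaks the symmetry of 1 and sets C2′ (S) and C3′ (S).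

Step 3
Reactants: 5 hydroxy pyranone
Product: 7 tert-butyl{[(2S,3S)-2-{(6Z)-4-[(tert-butyldimethylsilyl)oxy]-6-ethylidene-3,5-dimethyl-6H-pyran-2-yl}pentan-3-yl]oxy}dimethylsilane, via bis-silylated pyrylium triflate 6 (not isolated)
Conditions: TBSOTf (2.3 equiv), Et3N (3.5 equiv), CH2Cl2, 0 °C; pentane, filter through basic alumina
Reagents that add atoms: TBSOTf, CC(C)(C)[Si](C)(C)OS(=O)(=O)C(F)(F)F
Why: The same soft enolisation after O-silylation of the alcohol; Et3N takes a proton from the unhindered CH2 of the remaining ethyl arm rather than the tertiary C2′–H (the alternative tetrasubstituted alkylidene suffers A(1,3) strain), so C2′/C3′ are untouched and the C3′ oxygen is protected in the same operation.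

Step 4
Reactants: 7 ring A trienol ether; 8 (E)-3-ethoxy-2-methylprop-2-enal
Product: 10 (2E,4S)-4-{6-[(2S,3S)-3-(tert-butyldimethylsilyloxy)pentan-2-yl]-3,5-dimethyl-4-oxo-4H-pyran-2-yl}-2-methylpent-2-enal, via hydroxy enol ether adduct 9 (not isolated)
Conditions: 8 (1.5 equiv), SiCl4 (1.5 equiv), (R,R)-bisphosphoramide (5 mol %), i-Pr2NEt (10 mol %), CH2Cl2, −78 °C; aq NaHCO3; then PPTS (cat.), acetone–H2O, 0 °C
Reagents that add atoms: water, O
Why: Proposed new method: the same catalytic vinylogous Mukaiyama aldol with the vinylogous formate 8 (closest known: this reaction with α-methyl enals, and Stork–Danheiser-type addition/acid transposition of β-alkoxy enones); Re-face, anti-selective addition fixes C8 as S, and mild acid then ionises the γ-hydroxy enol ether of 9 and exchanges ethanol for water to leave the thermodynamically preferred (E)-enal, expending the transient carbinol centre.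

Step 5
Reactants: 11 S-ethyl propanethioate
Product: 13 tert-butyl{[(1Z)-1-(ethylsulfanyl)prop-1-en-1-yl]oxy}dimethylsilane, via lithium thioester enolate 12 (not isolated)
Conditions: LiN(i-Pr)2, THF, −78 °C; TBSCl, DMPU, −78 → 0 °C
Reagents that add atoms: TBSCl, CC(C)(C)[Si](C)(C)Cl
Why: Kinetic deprotonation (Ireland model) gives the enolate with OLi trans to methyl, which is trapped on oxygen (silyl ketene S,O-acetal formation).

Step 6
Reactants: 10 enal; 13 silyl ketene acetal
Product: 14 S-ethyl (2S,3R,4E,6S)-6-{6-[(2S,3S)-3-(tert-butyldimethylsilyloxy)pentan-2-yl]-3,5-dimethyl-4-oxo-4H-pyran-2-yl}-3-hydroxy-2,4-dimethylhept-4-enethioate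
Conditions: 13 (1.5 equiv), SiCl4 (1.5 equiv), (R,R)-bisphosphoramide (5 mol %), CH2Cl2, −78 °C; aq NaHCO3
Reagents that add atoms: none
Why: Lewis-base-catalysed SiCl4 Mukaiyama aldol: propanoate-type silyl ketene acetals add to α-methyl enals through an open transition state that is anti-selective whatever the ketene acetal geometry, and Re-face attack under catalyst control gives C5 (R) with C4 anti; the conditions are non-basic at −78 °C, so the doubly activated C8–H is not disturbed.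

Step 7
Reactants: 14 hydroxy thioester
Product: 15 S-ethyl (2S,3R,4E,6S)-6-{6-[(2S,3S)-3-(tert-butyldimethylsilyloxy)pentan-2-yl]-3,5-dimethyl-4-oxo-4H-pyran-2-yl}-2,4-dimethyl-3-(propanoyloxy)hept-4-enethioate
Conditions: (EtCO)2O, pyridine, DMAP (cat.), CH2Cl2, 0 °C
Reagents that add atoms: propanoic anhydride, CCC(=O)OC(=O)CC
Why: DMAP-catalysed acylation of the only free hydroxyl (O5), the ring A arm hydroxyl being masked as its TBS ether.

Step 8
Reactants: 15 propanoyloxy thioester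
Product: 16 (2S,3R,4E,6S)-6-{6-[(2S,3S)-3-(tert-butyldimethylsilyloxy)pentan-2-yl]-3,5-dimethyl-4-oxo-4H-pyran-2-yl}-2,4-dimethyl-1-oxohept-4-en-3-yl propanoate
Conditions: Et3SiH, 10% Pd/C, acetone, rt
Reagents that add atoms: none
Why: Fukuyama reduction: palladium inserts into the thioester C–S bond and the silane delivers hydride, giving the aldehyde without base and without touching the O-ester, pyranones, silyl ether or trisubstituted alkene, so the β-acyloxy aldehyde neither eliminates nor epimerises.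

Step 9
Reactants: 16 aldehyde; 3 silyl trienol ether
Product: 17 (2R,3R,4R,5R,6E,8S)-8-{6-[(2S,3S)-3-(tert-butyldimethylsilyloxy)pentan-2-yl]-3,5-dimethyl-4-oxo-4H-pyran-2-yl}-2-(6-ethyl-3,5-dimethyl-4-oxo-4H-pyran-2-yl)-3-hydroxy-4,6-dimethylnon-6-en-5-yl propanoate
Conditions: 3 (1.5 equiv), SiCl4 (1.5 equiv), (S,S)-bisphosphoramide (10 mol %), i-Pr2NEt (10 mol %), CH2Cl2, −78 → −50 °C; aq NaHCO3
Reagents that add atoms: none
Why: Proposed new method: second use of the catalytic vinylogous Mukaiyama aldol of 3 (closest known reaction as in step 2), here as a matched double stereodifferentiation in which the Si face chosen by the (S,S)-catalyst is also the Felkin–Anh face (C3/C4 syn) and the 1,3-anti face relative to the C5 acyloxy group, while the open transition state gives C2/C3 anti, setting C2 (R) and C3 (R).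

Step 10
Reactants: 17 C3 alcohol
Product: 18 (2R,3R,4R,5R,6E,8S)-3-acetoxy-8-{6-[(2S,3S)-3-(tert-butyldimethylsilyloxy)pentan-2-yl]-3,5-dimethyl-4-oxo-4H-pyran-2-yl}-2-(6-ethyl-3,5-dimethyl-4-oxo-4H-pyran-2-yl)-4,6-dimethylnon-6-en-5-yl propanoate
Conditions: Ac2O, pyridine, DMAP (cat.), CH2Cl2, 0 °C → rt
Reagents that add atoms: acetic anhydride, CC(=O)OC(C)=O
Why: DMAP-catalysed acetylation of the single free secondary alcohol; the weak base at low temperature avoids β-elimination toward the pyranone.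

Step 11
Reactants: 18 silyl ether
Product: 19 CNP0265513.1, (2R,3R,4R,5R,6E,8S)-3-acetoxy-2-(6-ethyl-3,5-dimethyl-4-oxo-4H-pyran-2-yl)-8-{6-[(2S,3S)-3-hydroxypentan-2-yl]-3,5-dimethyl-4-oxo-4H-pyran-2-yl}-4,6-dimethylnon-6-en-5-yl propanoate
Conditions: HF·pyridine, pyridine, THF, 0 °C → rt
Reagents that add atoms: none
Why: Fluoride-driven Si–O cleavage (desilylation) under buffered conditions leaves both esters, the skipped alkene and the β-acyloxy pyranone units intact and frees the C3′ hydroxyl.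

## Compound list

1 | 2,6-diethyl-3,5-dimethyl-4H-pyran-4-one | CCc1oc(CC)c(C)c(=O)c1C | starting material
2 | 4-[(tert-butyldimethylsilyl)oxy]-2,6-diethyl-3,5-dimethylpyrylium triflate | CCc1[o+]c(CC)c(C)c(O[Si](C)(C)C(C)(C)C)c1C.[O-]S(=O)(=O)C(F)(F)F | intermediate
3 | tert-butyl{[(2Z)-6-ethyl-2-ethylidene-3,5-dimethyl-2H-pyran-4-yl]oxy}dimethylsilane | C/C=C1\OC(CC)=C(C)C(O[Si](C)(C)C(C)(C)C)=C1C | intermediate
4 | propanal | CCC=O | starting material
5 | 2-ethyl-6-[(2S,3S)-3-hydroxypentan-2-yl]-3,5-dimethyl-4H-pyran-4-one | CCc1oc([C@@H](C)[C@@H](O)CC)c(C)c(=O)c1C | intermediate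
6 | 4-[(tert-butyldimethylsilyl)oxy]-2-[(2S,3S)-3-(tert-butyldimethylsilyloxy)pentan-2-yl]-6-ethyl-3,5-dimethylpyrylium triflate | CCc1[o+]c([C@@H](C)[C@@H](O[Si](C)(C)C(C)(C)C)CC)c(C)c(O[Si](C)(C)C(C)(C)C)c1C.[O-]S(=O)(=O)C(F)(F)F | intermediate
7 | tert-butyl{[(2S,3S)-2-{(6Z)-4-[(tert-butyldimethylsilyl)oxy]-6-ethylidene-3,5-dimethyl-6H-pyran-2-yl}pentan-3-yl]oxy}dimethylsilane | C/C=C1\OC([C@@H](C)[C@@H](O[Si](C)(C)C(C)(C)C)CC)=C(C)C(O[Si](C)(C)C(C)(C)C)=C1C | intermediate
8 | (E)-3-ethoxy-2-methylprop-2-enal | CCO/C=C(\C)C=O | starting material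
9 | 2-[(2S,3R,4E)-5-ethoxy-3-hydroxy-4-methylpent-4-en-2-yl]-6-[(2S,3S)-3-(tert-butyldimethylsilyloxy)pentan-2-yl]-3,5-dimethyl-4H-pyran-4-one | CCO/C=C(\C)[C@H](O)[C@H](C)c1oc([C@@H](C)[C@@H](O[Si](C)(C)C(C)(C)C)CC)c(C)c(=O)c1C | intermediate
10 | (2E,4S)-4-{6-[(2S,3S)-3-(tert-butyldimethylsilyloxy)pentan-2-yl]-3,5-dimethyl-4-oxo-4H-pyran-2-yl}-2-methylpent-2-enal | O=C/C(C)=C/[C@H](C)c1oc([C@@H](C)[C@@H](O[Si](C)(C)C(C)(C)C)CC)c(C)c(=O)c1C | intermediate
11 | S-ethyl propanethioate | CCC(=O)SCC | starting material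
12 | lithium (1Z)-1-(ethylsulfanyl)prop-1-en-1-olate | C/C=C(/[O-])SCC.[Li+] | intermediate
13 | tert-butyl{[(1Z)-1-(ethylsulfanyl)prop-1-en-1-yl]oxy}dimethylsilane | C/C=C(/O[Si](C)(C)C(C)(C)C)SCC | intermediate
14 | S-ethyl (2S,3R,4E,6S)-6-{6-[(2S,3S)-3-(tert-butyldimethylsilyloxy)pentan-2-yl]-3,5-dimethyl-4-oxo-4H-pyran-2-yl}-3-hydroxy-2,4-dimethylhept-4-enethioate | CCSC(=O)[C@@H](C)[C@@H](O)/C(C)=C/[C@H](C)c1oc([C@@H](C)[C@@H](O[Si](C)(C)C(C)(C)C)CC)c(C)c(=O)c1C | intermediate
15 | S-ethyl (2S,3R,4E,6S)-6-{6-[(2S,3S)-3-(tert-butyldimethylsilyloxy)pentan-2-yl]-3,5-dimethyl-4-oxo-4H-pyran-2-yl}-2,4-dimethyl-3-(propanoyloxy)hept-4-enethioate | CCSC(=O)[C@@H](C)[C@@H](OC(=O)CC)/C(C)=C/[C@H](C)c1oc([C@@H](C)[C@@H](O[Si](C)(C)C(C)(C)C)CC)c(C)c(=O)c1C | intermediate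
16 | (2S,3R,4E,6S)-6-{6-[(2S,3S)-3-(tert-butyldimethylsilyloxy)pentan-2-yl]-3,5-dimethyl-4-oxo-4H-pyran-2-yl}-2,4-dimethyl-1-oxohept-4-en-3-yl propanoate | O=C[C@@H](C)[C@@H](OC(=O)CC)/C(C)=C/[C@H](C)c1oc([C@@H](C)[C@@H](O[Si](C)(C)C(C)(C)C)CC)c(C)c(=O)c1C | intermediate
17 | (2R,3R,4R,5R,6E,8S)-8-{6-[(2S,3S)-3-(tert-butyldimethylsilyloxy)pentan-2-yl]-3,5-dimethyl-4-oxo-4H-pyran-2-yl}-2-(6-ethyl-3,5-dimethyl-4-oxo-4H-pyran-2-yl)-3-hydroxy-4,6-dimethylnon-6-en-5-yl propanoate | CCC(=O)O[C@@H](/C(C)=C/[C@H](C)c1oc([C@@H](C)[C@@H](O[Si](C)(C)C(C)(C)C)CC)c(C)c(=O)c1C)[C@H](C)[C@@H](O)[C@@H](C)c1oc(CC)c(C)c(=O)c1C | intermediate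
18 | (2R,3R,4R,5R,6E,8S)-3-acetoxy-8-{6-[(2S,3S)-3-(tert-butyldimethylsilyloxy)pentan-2-yl]-3,5-dimethyl-4-oxo-4H-pyran-2-yl}-2-(6-ethyl-3,5-dimethyl-4-oxo-4H-pyran-2-yl)-4,6-dimethylnon-6-en-5-yl propanoate | CCC(=O)O[C@@H](/C(C)=C/[C@H](C)c1oc([C@@H](C)[C@@H](O[Si](C)(C)C(C)(C)C)CC)c(C)c(=O)c1C)[C@H](C)[C@@H](OC(C)=O)[C@@H](C)c1oc(CC)c(C)c(=O)c1C | intermediate
19 | CNP0265513.1, (2R,3R,4R,5R,6E,8S)-3-acetoxy-2-(6-ethyl-3,5-dimethyl-4-oxo-4H-pyran-2-yl)-8-{6-[(2S,3S)-3-hydroxypentan-2-yl]-3,5-dimethyl-4-oxo-4H-pyran-2-yl}-4,6-dimethylnon-6-en-5-yl propanoate | CCC(=O)O[C@@H](/C(C)=C/[C@H](C)c1oc([C@@H](C)[C@@H](O)CC)c(C)c(=O)c1C)[C@H](C)[C@@H](OC(C)=O)[C@@H](C)c1oc(CC)c(C)c(=O)c1C | target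

## Step count and risks

Total steps: 11. Longest linear sequence: 10 (steps 1, 2, 3, 4, 6, 7, 8, 9, 10, 11; step 5 is a one-step side branch).

The three steps most likely to fail:

**Step 2.** The trienol ether 3 is an untested nucleophile class for this catalysis, propanal is an aliphatic (less reactive) aldehyde, and the product pyranone carbonyl may compete with the catalyst for silicon. Fallback, setting out from 1 and coming back at 5: lithiate 1 with LiN(SiMe3)2 (2.1 equiv, THF, −78 °C) and acylate with N-methoxy-N-methylpropanamide to give the racemic, configurationally labile ketone 2-ethyl-3,5-dimethyl-6-(3-oxopentan-2-yl)-4H-pyran-4-one F1. A ketoreductase chosen from a commercial panel (NADP+, i-PrOH, pH 7.5 buffer, 30 °C) then reduces F1 with dynamic kinetic resolution of the acidic α-centre to 5, so C–C bond formation and stereocontrol are separated.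

**Step 4.** The vinylogous formate 8 may react sluggishly or at its β-carbon, the ionisable adduct may add a second nucleophile, and the C8–H of enal 10 is doubly activated. Fallback, setting out from 7 and coming back at 10: run the same catalytic vinylogous aldol with methacrolein, an ordinary α-branched enal, to give 2-[(2S,3R)-3-hydroxy-4-methylpent-4-en-2-yl]-6-[(2S,3S)-3-(tert-butyldimethylsilyloxy)pentan-2-yl]-3,5-dimethyl-4H-pyran-4-one F2. Ph3SiOReO3 (2 mol %, Et2O, −50 → 0 °C) moves the hydroxyl by 1,3-transposition to the primary allylic alcohol 2-[(2S,3E)-5-hydroxy-4-methylpent-3-en-2-yl]-6-[(2S,3S)-3-(tert-butyldimethylsilyloxy)pentan-2-yl]-3,5-dimethyl-4H-pyran-4-one F3, driven by the more substituted alkene, and MnO2 (CH2Cl2, rt) oxidises F3 to 10 under neutral conditions.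

**Step 9.** The aldehyde 16 is α-branched, aliphatic and β-acyloxy, so it is slow and prone to elimination, and the nucleophile class is new. Fallback, setting out from 14 (with 1) and coming back at 17, replacing steps 7 to 9: add the lithium alkoxide of 14 to the lithium dienolate of 1 (LiN(SiMe3)2, THF, −78 °C) so that the thioester acylates the ethyl arm of ring B. This gives the β-hydroxy ketone 2-ethyl-3,5-dimethyl-6-[(4S,5R,6E,8S)-5-hydroxy-4,6-dimethyl-3-oxo-8-{6-[(2S,3S)-3-(tert-butyldimethylsilyloxy)pentan-2-yl]-3,5-dimethyl-4-oxo-4H-pyran-2-yl}non-6-en-2-yl]-4H-pyran-4-one F4, as interconverting C2 epimers. An Evans–Tishchenko reduction (propanal, SmI2 30 mol %, THF, −10 °C) then delivers hydride to the C3 ketone (new OH anti to O5), transfers the propanoyl group to O5, and through Felkin-matched dynamic kinetic resolution of the labile C2 centre gives 17.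

## Further compounds

F1 | step 2 | 2-ethyl-3,5-dimethyl-6-(3-oxopentan-2-yl)-4H-pyran-4-one (racemic) | CCC(=O)C(C)c1oc(CC)c(C)c(=O)c1C
F2 | step 4 | 2-[(2S,3R)-3-hydroxy-4-methylpent-4-en-2-yl]-6-[(2S,3S)-3-(tert-butyldimethylsilyloxy)pentan-2-yl]-3,5-dimethyl-4H-pyran-4-one | C=C(C)[C@H](O)[C@H](C)c1oc([C@@H](C)[C@@H](O[Si](C)(C)C(C)(C)C)CC)c(C)c(=O)c1C
F3 | step 4 | 2-[(2S,3E)-5-hydroxy-4-methylpent-3-en-2-yl]-6-[(2S,3S)-3-(tert-butyldimethylsilyloxy)pentan-2-yl]-3,5-dimethyl-4H-pyran-4-one | OC/C(C)=C/[C@H](C)c1oc([C@@H](C)[C@@H](O[Si](C)(C)C(C)(C)C)CC)c(C)c(=O)c1C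
F4 | step 9 | 2-ethyl-3,5-dimethyl-6-[(4S,5R,6E,8S)-5-hydroxy-4,6-dimethyl-3-oxo-8-{6-[(2S,3S)-3-(tert-butyldimethylsilyloxy)pentan-2-yl]-3,5-dimethyl-4-oxo-4H-pyran-2-yl}non-6-en-2-yl]-4H-pyran-4-one (C2 epimers) | CCc1oc(C(C)C(=O)[C@@H](C)[C@@H](O)/C(C)=C/[C@H](C)c2oc([C@@H](C)[C@@H](O[Si](C)(C)C(C)(C)C)CC)c(C)c(=O)c2C)c(C)c(=O)c1C
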